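**Retrosynthetic overview**

1. Selaginellin F ⇒ triarylcarbinol 23 (acid unmasking, loss of water) ⇒ lactone 19 plus two equivalents of a 4-oxyphenyllithium, so both aryl rings on the methide carbon arrive by double addition to one carbonyl.
2. Feature used: the central benzene carries four adjacent substituents (C1 2,4-dihydroxyphenyl, C2 methide carbon, C3 arylethynyl, C4 CH2OH), and the oxygen of the resorcinol 2-OH is one C–O bond short of the methide carbon, so the C1 aryl ring and C2 can be tied together as the lactone ring of a 6H-benzo[c]chromen-6-one.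
3. 19 ⇒ dihydro lactone 18 (dehydrogenation) ⇒ aryl ester 17 by an intramolecular Diels–Alder reaction: the ester is the tether, the α,β-triple bond of a 2,4-diynoate is the dienophile, and the second triple bond is carried through as the arylethynyl arm.
4. 17 ⇒ dienylphenol 8 (from 2,4-dihydroxybenzaldehyde, vinylogous Horner–Wadsworth–Emmons) plus diynoic acid 16 (from 4-iodophenol, Sonogashira then Cadiot–Chodkiewicz).
5. Ring order: both outer oxygenated benzene rings are bought; lactone ring and central carbocycle close in one step; the central ring is aromatised; the lactone is opened as the two 4-oxyphenyl rings are attached; the quinoid ring is generated last.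

Key step: step 13

Assumption: the target is taken to exist as the open quinone methide written in its SMILES; cycloadduct 18 is racemic and one enantiomer is written.

**Route**

Step 1
Reactants: 1 2,4-dihydroxybenzaldehyde
Product: 2 2-hydroxy-4-(methoxymethoxy)benzaldehyde
Conditions: MOMCl (1.05 equiv), K2CO3, acetone, 0 °C to rt
Reagents that add atoms: chloromethyl methyl ether (MOMCl), COCCl
Why: Williamson etherification in which the 2-OH, held in a hydrogen bond to the formyl group, is the weaker nucleophile, so one equivalent of MOMCl should alkylate the 4-OH selectively.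

Step 2
Reactants: 2 2-hydroxy-4-(methoxymethoxy)benzaldehyde
Product: 3 2-(tert-butyldimethylsilyloxy)-4-(methoxymethoxy)benzaldehyde
Conditions: TBSCl, imidazole, DMF, rt
Reagents that add atoms: tert-butyldimethylsilyl chloride (TBSCl), CC(C)(C)[Si](C)(C)Cl
Why: imidazole-promoted silylation of the phenol, which prevents formation of an ortho-formyl phenoxide (a vinylogous carboxylate) that would make the aldehyde a poor electrophile in the olefination.

Step 3
Reactants: 3 2-(tert-butyldimethylsilyloxy)-4-(methoxymethoxy)benzaldehyde; 4 triethyl 4-phosphonocrotonate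
Product: 5 ethyl (2E,4E)-5-[2-(tert-butyldimethylsilyloxy)-4-(methoxymethoxy)phenyl]penta-2,4-dienoate
Conditions: 4 (1.3 equiv), LiN(SiMe3)2 (1.25 equiv), THF, −78 °C; then 3, −78 °C to rt
Reagents that add atoms: none
Why: vinylogous Horner–Wadsworth–Emmons olefination in which the delocalised phosphonate anion reacts at the carbon bearing phosphorus and reversible addition to the aryl aldehyde favours the new (E)-alkene, while the crotonate double bond keeps its E geometry.

Step 4
Reactants: 5 ethyl (2E,4E)-5-[2-(tert-butyldimethylsilyloxy)-4-(methoxymethoxy)phenyl]penta-2,4-dienoate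
Product: 6 (2E,4E)-5-[2-(tert-butyldimethylsilyloxy)-4-(methoxymethoxy)phenyl]penta-2,4-dien-1-ol
Conditions: i-Bu2AlH (2.3 equiv), CH2Cl2, −78 °C; aq. potassium sodium tartrate
Reagents that add atoms: none
Why: two hydride transfers from i-Bu2AlH reduce the conjugated ester in the 1,2-sense to the dienol without touching the silyl or MOM ethers.

Step 5
Reactants: 6 (2E,4E)-5-[2-(tert-butyldimethylsilyloxy)-4-(methoxymethoxy)phenyl]penta-2,4-dien-1-ol
Product: 7 tert-butyl{[(2E,4E)-5-[2-(tert-butyldimethylsilyloxy)-4-(methoxymethoxy)phenyl]penta-2,4-dien-1-yl]oxy}dimethylsilane (bis-silyl ether)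
Conditions: TBSCl (1.2 equiv), imidazole, CH2Cl2, 0 °C to rt
Reagents that add atoms: tert-butyldimethylsilyl chloride (TBSCl), CC(C)(C)[Si](C)(C)Cl
Why: imidazole-promoted silylation of the unhindered primary allylic alcohol.

Step 6
Reactants: 7 bis-silyl ether
Product: 8 2-[(1E,3E)-5-(tert-butyldimethylsilyloxy)penta-1,3-dien-1-yl]-5-(methoxymethoxy)phenol
Conditions: Cs2CO3 (0.5 equiv), DMF/H2O (10:1), rt
Reagents that add atoms: none
Why: mild basic hydrolysis cleaves the aryl silyl ether selectively because phenoxide is a far better leaving group from silicon than an alkoxide, so the primary silyl ether stays.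

Step 7
Reactants: 9 4-iodophenol
Product: 10 1-iodo-4-(methoxymethoxy)benzene
Conditions: MOMCl, i-Pr2NEt, CH2Cl2, 0 °C to rt
Reagents that add atoms: chloromethyl methyl ether (MOMCl), COCCl
Why: O-alkylation of the phenol with MOMCl under amine base (Williamson type).

Step 8
Reactants: 10 1-iodo-4-(methoxymethoxy)benzene; 11 trimethylsilylacetylene
Product: 12 {[4-(methoxymethoxy)phenyl]ethynyl}trimethylsilane
Conditions: PdCl2(PPh3)2 (2 mol%), CuI (4 mol%), Et3N, THF, rt
Reagents that add atoms: none
Why: Sonogashira coupling, in which oxidative addition of the aryl iodide to zerovalent palladium is fast at room temperature and the silyl group blocks the second alkyne terminus.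

Step 9
Reactants: 12 {[4-(methoxymethoxy)phenyl]ethynyl}trimethylsilane
Product: 13 1-ethynyl-4-(methoxymethoxy)benzene
Conditions: K2CO3 (0.2 equiv), MeOH, rt
Reagents that add atoms: none
Why: protodesilylation, in which methoxide attacks silicon and the released acetylide is protonated by methanol, so catalytic base suffices.

Step 10
Reactants: 13 1-ethynyl-4-(methoxymethoxy)benzene
Product: 14 1-(bromoethynyl)-4-(methoxymethoxy)benzene
Conditions: NBS (1.1 equiv), AgNO3 (10 mol%), acetone, rt, dark
Reagents that add atoms: N-bromosuccinimide (NBS), O=C1CCC(=O)N1Br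
Why: silver-catalysed bromination of the terminal alkyne through a silver acetylide, which reacts with NBS faster than the alkoxyarene ring does.

Step 11
Reactants: 14 1-(bromoethynyl)-4-(methoxymethoxy)benzene; 15 propiolic acid
Product: 16 5-[4-(methoxymethoxy)phenyl]penta-2,4-diynoic acid
Conditions: CuCl (10 mol%), NH2OH·HCl (cat.), 30% aq. n-BuNH2, MeOH, 0 °C; cold aq. citric acid to pH 3
Reagents that add atoms: none
Why: Cadiot–Chodkiewicz coupling of the copper acetylide of the propiolate salt with the bromoalkyne, with hydroxylamine keeping copper monovalent to suppress Glaser homocoupling and the low temperature preventing decarboxylation.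

Step 12
Reactants: 8 2-[(1E,3E)-5-(tert-butyldimethylsilyloxy)penta-1,3-dien-1-yl]-5-(methoxymethoxy)phenol; 16 5-[4-(methoxymethoxy)phenyl]penta-2,4-diynoic acid
Product: 17 2-[(1E,3E)-5-(tert-butyldimethylsilyloxy)penta-1,3-dien-1-yl]-5-(methoxymethoxy)phenyl 5-[4-(methoxymethoxy)phenyl]penta-2,4-diynoate
Conditions: DCC (1.1 equiv), DMAP (5 mol%), CH2Cl2, −20 to 0 °C; used promptly
Reagents that add atoms: none
Why: Steglich esterification through the O-acylisourea, with low temperature and only catalytic DMAP limiting conjugate addition to the diynoate.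

Step 13
Reactants: 17 dienylaryl diynoate
Product: 18 cis-8-[(tert-butyldimethylsilyloxy)methyl]-3-(methoxymethoxy)-7-{[4-(methoxymethoxy)phenyl]ethynyl}-8,10a-dihydro-6H-benzo[c]chromen-6-one (racemic, 8-H and 10a-H on the same face, (8R,10aR) enantiomer written)
Conditions: toluene (0.005 M), BHT (10 mol%), 120 °C, sealed tube, Ar
Reagents that add atoms: none
Why: a concerted, thermally allowed [4+2] cycloaddition of normal electron demand joins the (E,E)-diene, made electron-rich by the para-oxygenated aryl ring, to the ester-activated α,β-triple bond of the diynoate; the closest known reaction type is the intramolecular Diels–Alder reaction of 2-dienylaryl propiolates and related ester-tethered alkynoates, which gives benzo[c]chromen-6-ones after oxidation. The aryl-bearing diene terminus bonds to C-α, closing the six-membered lactone as a fused ring across the four-atom tether (two arene carbons, O, C=O), and the CH2OSi-bearing terminus bonds to C-β, closing the carbocycle as a 1,4-cyclohexadiene. The two new stereocentres (C8 and C10a) are set cis by suprafacial addition to the (E,E)-diene, are racemic, and are erased in the next step. The step needs site selectivity between the two triple bonds and a single regiochemistry: the tether lets only the α,β-alkyne reach the diene, and only with C-α on the aryl-bearing terminus, while high dilution keeps the remote alkyne from reacting intermolecularly. The ortho-fused arene holds the ester oxygen and the diene on the same side, and the aryl ester rotates easily into the reactive conformer, so the closure should run at moderate temperature.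

Step 14
Reactants: 18 cis-8,10a-dihydro lactone
Product: 19 8-[(tert-butyldimethylsilyloxy)methyl]-3-(methoxymethoxy)-7-{[4-(methoxymethoxy)phenyl]ethynyl}-6H-benzo[c]chromen-6-one
Conditions: DDQ (1.2 equiv), toluene, rt
Reagents that add atoms: none
Why: quinone dehydrogenation, in which DDQ abstracts hydride from a doubly allylic ring C–H and the cation loses a proton, the gain of aromaticity making oxidation of the 1,4-cyclohexadiene easy and removing both stereocentres.

Step 15
Reactants: 19 benzo[c]chromen-6-one; 20 1-bromo-4-(methoxymethoxy)benzene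
Product: 23 {2'-hydroxy-4'-(methoxymethoxy)-4-[(tert-butyldimethylsilyloxy)methyl]-3-{[4-(methoxymethoxy)phenyl]ethynyl}biphenyl-2-yl}bis[4-(methoxymethoxy)phenyl]methanol, via 4-(methoxymethoxy)phenyllithium 21 (not isolated), via ring-opened hydroxybiaryl diaryl ketone 22 (not isolated)
Conditions: 20 (4.5 equiv), n-BuLi (4.4 equiv), THF, −78 °C; then 19, −78 to 0 °C; sat. aq. NH4Cl; Et3N-deactivated silica
Reagents that add atoms: none
Why: bromine–lithium exchange gives aryllithium 21, whose 1,2-addition to the lactone carbonyl gives a hemiketal alkoxide that expels the phenoxide to leave ketone 22, and a second addition to this ketone, whose slim alkynyl neighbour leaves the carbonyl accessible, gives the tertiary alkoxide (double organolithium addition to an ester).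

Step 16
Reactants: 23 protected triarylcarbinol
Product: 25 Selaginellin F, via hexahydroxy triarylcarbinol 24 (not isolated)
Conditions: conc. HCl (cat.), MeOH/THF (3:1), 45 °C; then aq. NaHCO3 to pH 6–7
Reagents that add atoms: none
Why: acid-catalysed acetal exchange with methanol removes the four MOM groups and methanolysis removes the silyl ether, while the triarylcarbinol ionises to a cation stabilised by two para-hydroxyphenyl rings that loses a phenolic proton on neutralisation to give the quinone methide (fuchsone formation as in triarylmethane dyes), with no stereocentre or alkene isomer involved because the quinoid ring is symmetric.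

**Compound list**

1 | 2,4-dihydroxybenzaldehyde | O=Cc1ccc(O)cc1O | starting material
2 | 2-hydroxy-4-(methoxymethoxy)benzaldehyde | O=Cc1ccc(OCOC)cc1O | intermediate
3 | 2-(tert-butyldimethylsilyloxy)-4-(methoxymethoxy)benzaldehyde | O=Cc1ccc(OCOC)cc1O[Si](C)(C)C(C)(C)C | intermediate
4 | triethyl 4-phosphonocrotonate | CCOC(=O)/C=C/CP(=O)(OCC)OCC | starting material
5 | ethyl (2E,4E)-5-[2-(tert-butyldimethylsilyloxy)-4-(methoxymethoxy)phenyl]penta-2,4-dienoate | CCOC(=O)/C=C/C=C/c1ccc(OCOC)cc1O[Si](C)(C)C(C)(C)C | intermediate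
6 | (2E,4E)-5-[2-(tert-butyldimethylsilyloxy)-4-(methoxymethoxy)phenyl]penta-2,4-dien-1-ol | OC/C=C/C=C/c1ccc(OCOC)cc1O[Si](C)(C)C(C)(C)C | intermediate
7 | tert-butyl{[(2E,4E)-5-[2-(tert-butyldimethylsilyloxy)-4-(methoxymethoxy)phenyl]penta-2,4-dien-1-yl]oxy}dimethylsilane | COCOc1ccc(/C=C/C=C/CO[Si](C)(C)C(C)(C)C)c(O[Si](C)(C)C(C)(C)C)c1 | intermediate
8 | 2-[(1E,3E)-5-(tert-butyldimethylsilyloxy)penta-1,3-dien-1-yl]-5-(methoxymethoxy)phenol | COCOc1ccc(/C=C/C=C/CO[Si](C)(C)C(C)(C)C)c(O)c1 | intermediate
9 | 4-iodophenol | Oc1ccc(I)cc1 | starting material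
10 | 1-iodo-4-(methoxymethoxy)benzene | COCOc1ccc(I)cc1 | intermediate
11 | trimethylsilylacetylene | C#C[Si](C)(C)C | starting material
12 | {[4-(methoxymethoxy)phenyl]ethynyl}trimethylsilane | COCOc1ccc(C#C[Si](C)(C)C)cc1 | intermediate
13 | 1-ethynyl-4-(methoxymethoxy)benzene | C#Cc1ccc(OCOC)cc1 | intermediate
14 | 1-(bromoethynyl)-4-(methoxymethoxy)benzene | BrC#Cc1ccc(OCOC)cc1 | intermediate
15 | propiolic acid | C#CC(=O)O | starting material
16 | 5-[4-(methoxymethoxy)phenyl]penta-2,4-diynoic acid | OC(=O)C#CC#Cc1ccc(OCOC)cc1 | intermediate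
17 | 2-[(1E,3E)-5-(tert-butyldimethylsilyloxy)penta-1,3-dien-1-yl]-5-(methoxymethoxy)phenyl 5-[4-(methoxymethoxy)phenyl]penta-2,4-diynoate | COCOc1ccc(/C=C/C=C/CO[Si](C)(C)C(C)(C)C)c(OC(=O)C#CC#Cc2ccc(OCOC)cc2)c1 | intermediate
18 | cis-8-[(tert-butyldimethylsilyloxy)methyl]-3-(methoxymethoxy)-7-{[4-(methoxymethoxy)phenyl]ethynyl}-8,10a-dihydro-6H-benzo[c]chromen-6-one, racemic, (8R,10aR) enantiomer written | COCOc1ccc2c(c1)OC(=O)C1=C(C#Cc3ccc(OCOC)cc3)[C@H](CO[Si](C)(C)C(C)(C)C)C=C[C@@H]12 | intermediate
19 | 8-[(tert-butyldimethylsilyloxy)methyl]-3-(methoxymethoxy)-7-{[4-(methoxymethoxy)phenyl]ethynyl}-6H-benzo[c]chromen-6-one | COCOc1ccc2c(c1)OC(=O)c1c(C#Cc3ccc(OCOC)cc3)c(CO[Si](C)(C)C(C)(C)C)ccc12 | intermediate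
20 | 1-bromo-4-(methoxymethoxy)benzene | COCOc1ccc(Br)cc1 | starting material
21 | 4-(methoxymethoxy)phenyllithium | [Li]c1ccc(OCOC)cc1 | intermediate (not isolated)
22 | {2'-hydroxy-4'-(methoxymethoxy)-4-[(tert-butyldimethylsilyloxy)methyl]-3-{[4-(methoxymethoxy)phenyl]ethynyl}biphenyl-2-yl}[4-(methoxymethoxy)phenyl]methanone | COCOc1ccc(-c2ccc(CO[Si](C)(C)C(C)(C)C)c(C#Cc3ccc(OCOC)cc3)c2C(=O)c2ccc(OCOC)cc2)c(O)c1 | intermediate (not isolated)
23 | {2'-hydroxy-4'-(methoxymethoxy)-4-[(tert-butyldimethylsilyloxy)methyl]-3-{[4-(methoxymethoxy)phenyl]ethynyl}biphenyl-2-yl}bis[4-(methoxymethoxy)phenyl]methanol | COCOc1ccc(-c2ccc(CO[Si](C)(C)C(C)(C)C)c(C#Cc3ccc(OCOC)cc3)c2C(O)(c2ccc(OCOC)cc2)c2ccc(OCOC)cc2)c(O)c1 | intermediate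
24 | 2-[hydroxybis(4-hydroxyphenyl)methyl]-4-(hydroxymethyl)-3-[(4-hydroxyphenyl)ethynyl]biphenyl-2',4'-diol | OCc1ccc(-c2ccc(O)cc2O)c(C(O)(c2ccc(O)cc2)c2ccc(O)cc2)c1C#Cc1ccc(O)cc1 | intermediate (not isolated)
25 | Selaginellin F, 4-{[2',4'-dihydroxy-4-(hydroxymethyl)-3-[(4-hydroxyphenyl)ethynyl]biphenyl-2-yl](4-hydroxyphenyl)methylidene}cyclohexa-2,5-dien-1-one | O=C1C=CC(=C(c2ccc(O)cc2)c2c(-c3ccc(O)cc3O)ccc(CO)c2C#Cc2ccc(O)cc2)C=C1 | target

**Step count**

Total steps: 16. Longest linear sequence: 11 steps (steps 1–6, then 12–16).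

**Steps most likely to fail**

Step 13. The cycloaddition may be slow if the ester rests mainly in the conformer that holds the dienophile away from the diene. Thermal oligomerisation of the activated diynoate, or intermolecular cycloaddition at the remote alkyne, could then take over. The fallback sets out from phenol 8 and attaches the arylethynyl arm by cross-coupling after the benzannulation. Propiolic acid 15 would be brominated (NBS, AgNO3, acetone) to 3-bromopropiolic acid F1, which would be coupled to 8 with DCC to give the aryl 3-bromopropiolate F2. This small, strongly activated dienophile would undergo the same tethered Diels–Alder closure to the cis 7-bromo-8,10a-dihydro lactone F3, and DDQ would give the 7-bromobenzo[c]chromen-6-one F4. Sonogashira coupling of F4 with alkyne 13 (Pd(PPh3)4, CuI, Et3N, DMF, 70 °C) would rejoin the route at 19.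

Step 15. The second addition may stall, because the first adduct can rest as a cyclic hemiketal alkoxide and the ketone is flanked by two ortho substituents. On warming, the tertiary alkoxide may also add to the neighbouring alkyne. The fallback sets out from 19 and adds the two aryl groups separately. One equivalent of 21 at −78 °C and aqueous work-up would give ketone 22, now isolated. Its phenol would be capped (MOMCl, K2CO3, acetone) to give the 2'-O-MOM ketone F5, which can no longer close to a hemiketal. The less basic organocerium reagent made from 21 and CeCl3 would add at −78 °C to give the penta-MOM carbinol F6, and F6 under the conditions of step 16 would give 25 directly.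

Step 16. Under acid the triaryl cation may be captured by the neighbouring resorcinol 2'-OH, closing a 6,6-diaryl-6H-benzo[c]chromene instead of losing a proton to the quinone methide. Prolonged acid may also hydrate the alkyne. The fallback sets out from 23 and keeps the 2'-OH masked while acid is present. Allylation (allyl bromide, K2CO3, acetone) would give the allyl ether F7. The conditions of step 16 would then give the 2'-O-allyl quinone methide F8, in which no hydroxyl can reach the cation. Removal of the allyl group without acid (Pd(PPh3)4, K2CO3, MeOH, rt, then buffer to pH 6–7) would give 25.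

**Further compounds**

F1 | step 13 | 3-bromopropiolic acid | OC(=O)C#CBr
F2 | step 13 | 2-[(1E,3E)-5-(tert-butyldimethylsilyloxy)penta-1,3-dien-1-yl]-5-(methoxymethoxy)phenyl 3-bromopropiolate | COCOc1ccc(/C=C/C=C/CO[Si](C)(C)C(C)(C)C)c(OC(=O)C#CBr)c1
F3 | step 13 | cis-7-bromo-8-[(tert-butyldimethylsilyloxy)methyl]-3-(methoxymethoxy)-8,10a-dihydro-6H-benzo[c]chromen-6-one, racemic | COCOc1ccc2c(c1)OC(=O)C1=C(Br)[C@H](CO[Si](C)(C)C(C)(C)C)C=C[C@@H]12
F4 | step 13 | 7-bromo-8-[(tert-butyldimethylsilyloxy)methyl]-3-(methoxymethoxy)-6H-benzo[c]chromen-6-one | COCOc1ccc2c(c1)OC(=O)c1c(Br)c(CO[Si](C)(C)C(C)(C)C)ccc12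
F5 | step 15 | {2',4'-bis(methoxymethoxy)-4-[(tert-butyldimethylsilyloxy)methyl]-3-{[4-(methoxymethoxy)phenyl]ethynyl}biphenyl-2-yl}[4-(methoxymethoxy)phenyl]methanone | COCOc1ccc(-c2ccc(CO[Si](C)(C)C(C)(C)C)c(C#Cc3ccc(OCOC)cc3)c2C(=O)c2ccc(OCOC)cc2)c(OCOC)c1
F6 | step 15 | {2',4'-bis(methoxymethoxy)-4-[(tert-butyldimethylsilyloxy)methyl]-3-{[4-(methoxymethoxy)phenyl]ethynyl}biphenyl-2-yl}bis[4-(methoxymethoxy)phenyl]methanol | COCOc1ccc(-c2ccc(CO[Si](C)(C)C(C)(C)C)c(C#Cc3ccc(OCOC)cc3)c2C(O)(c2ccc(OCOC)cc2)c2ccc(OCOC)cc2)c(OCOC)c1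
F7 | step 16 | {2'-(allyloxy)-4'-(methoxymethoxy)-4-[(tert-butyldimethylsilyloxy)methyl]-3-{[4-(methoxymethoxy)phenyl]ethynyl}biphenyl-2-yl}bis[4-(methoxymethoxy)phenyl]methanol | COCOc1ccc(-c2ccc(CO[Si](C)(C)C(C)(C)C)c(C#Cc3ccc(OCOC)cc3)c2C(O)(c2ccc(OCOC)cc2)c2ccc(OCOC)cc2)c(OCC=C)c1
F8 | step 16 | 2'-O-allyl Selaginellin F, 4-{[2'-(allyloxy)-4'-hydroxy-4-(hydroxymethyl)-3-[(4-hydroxyphenyl)ethynyl]biphenyl-2-yl](4-hydroxyphenyl)methylidene}cyclohexa-2,5-dien-1-one | O=C1C=CC(=C(c2ccc(O)cc2)c2c(-c3ccc(O)cc3OCC=C)ccc(CO)c2C#Cc2ccc(O)cc2)C=C1
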